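**Remark (assumptions).** Atoms carry cembrane numbers: ring C1–C14, C15–C17 on C1, C18 on C4, C19 on C8, C20 on C12. Compounds 18–21 are drawn as the E-enone; a Z isomer formed in step 10 would converge at 22, where C4 becomes tetrahedral. Aldehyde 2 is made fresh because it is volatile.

## Analysis of the target

The target is a cembranoid whose 14-membered carbocycle (C1–C14) is bridged twice. A seven-membered lactone (C16–O–C12–C13–C14–C1–C15) carries the exocyclic methylene C15=C17, and an oxolane (O, C4, C5, C6, C7) spans C4 and C7; C8 bears a second exocyclic methylene (C19). The six stereocentres (1R, 2S, 4S, 7R, 11S, 12S) fall into two clusters. On the lactone side, the C11 carbinol sits next to the fully substituted, oxygen-bearing C12, and C11 is trans to C2 across the lactone ring (the C20 methyl is cis to C2). On the oxolane side, the C2 hydroxyl is 1,3-syn to the C4 ether oxygen, and the ring bonds to C3 and C8 are cis on the oxolane. The sensitive groups are the α-methylene lactone (a Michael acceptor), the C2 hydroxyl (γ to C16, able to reorganise the lactone under base), C1–H (epimerisable while C2 is a ketone) and the allylic C7 ether. The hard points are the tertiary lactone C–O bond at a quaternary stereocentre, the medium ring, and the two remote stereo clusters. The strategy rests on one feature: C16, C15, C1, C14, C13 and C12, with the C20 methyl on C12 and a carbon substituent on C1, are the carbon pattern of a 2-methyl-5-substituted cyclohexanone of the carvone type, with one oxygen inserted between C16 and C12.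

## Retrosynthetic reasoning

**C15=C17 and the silyl groups (29 ⇐ 28 ⇐ 24).** The methylene lactone is the most reactive group and is made last, by aminomethylation of the lactone enolate of 24 and elimination. Both hydroxyls stay silylated until then, because a free C2 alkoxide could attack C16.

**C2–H (23 ⇐ 22).** The C2 carbinol is traced to ketone 22. This ketone is the retron of an oxa-Michael addition, and its β-oxygen on C4 offers chelation control for the reduction.

**C4–O (22 ⇐ 21 ⇐ 20).** Cutting the C4–O bond of the oxolane gives the macrocyclic hydroxy enone 21. The forward step is a transannular, reversible 5-exo addition, so the quaternary C4 can settle relative to C7 inside the ring rather than being built beforehand.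

**C7–C8 (20 ⇐ 19).** The macrocycle is opened at C7–C8, between an aldehyde carbon and the internal carbon of a terminal alkyne. A reductive nickel-catalysed coupling in the exo mode would deliver the ring, the C7 oxygen and the C19 methylene in one step, and the alkyne is an inert passenger until then.

**C3–C4 (19 ⇐ 18 ⇐ 17 ⇐ 15 ⇐ 13 + 14).** The enone is cut at C3–C4. An enolate aldol of a C1 acetyl group with ketone 14 was rejected for three reasons: the terminal alkyne C–H is acidic, a C3 enolate can attack C16 in a five-membered mode, and C1 would be exposed to base. Instead C3 is made nucleophilic as an allylzinc species from allylic chloride 13. Ozonolysis of adduct 15 then reveals the C2 ketone of 17, and neutral dehydration gives 18.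

**C–Cl (13 ⇐ 12).** The isopropenyl group of lactone 12 already holds C2 and C3. An ene-type chlorination functionalises its methyl group without touching anything else.

**C16–O–C12 (12 ⇐ 10), the key disconnection.** Removing the ring oxygen returns cyclohexanone 10. The forward oxygen insertion makes the tertiary C12–O bond with retention, so the problem of a quaternary carbinol stereocentre becomes the problem of a quaternary carbon next to a ketone.

**C11–C12 and the C12 configuration (10 ⇐ 8 ⇐ 7 ⇐ 5 + 2; 5 ⇐ 3; 2 ⇐ 1).** The side chain is attached by an aldol reaction of a carvone-derived enolate with aldehyde 2. An unconstrained dihydrocarvone enolate should take up an electrophile along the chair-like axial trajectory, which puts the new bond cis to the C1 substituent; that is the sense known from annulations of dihydrocarvone, and it would give the wrong C12 epimer. The enolate is therefore generated from the cyclopropane-locked enone 5, made from 3. Its gem-dimethylcyclopropane (C1–C2–C15) blocks that face. Acid opening of 7 to bromide 8 and loss of HBr then restore the isopropenyl group of 10.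

## Alternatives that were turned down

**Alternative 1: furan–oxyallyl [4+3] cycloaddition.** The oxolane is disconnected at C3–C4 and C7–C8. In the forward step, 2-methylfuran A1 and the oxyallyl cation generated from the chiral allenamide A2 (by epoxidation and Lewis-acid ionisation) would combine to the bridged ketone A3.
- For: the cycloaddition is concerted across the furan, so C4 and C7 are necessarily cis, and the auxiliary fixes their absolute sense. The quaternary C4 ether needs no reversible addition. On this point it is stronger than the chosen route, which sets C7 in a macrocyclisation and C4 after it.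
- Against: A3 holds only C3–C8. The carbonyl carbon between C3 and C8 must be cut out of the seven-membered ring, the nitrogen on C3 removed, and the C5=C6 alkene saturated. The regiochemistry of the unsymmetrical furan must also be right. None of this helps with C12, C11 or C1, and the lactone and macrocycle are still to be built.
- Comparison: the chosen strategy gives up certainty at C4/C7. In return it takes C1, C12–C16 and C20 from one terpene and makes the hardest C–O bond stereospecifically, in far fewer steps overall.

**Alternative 2: Claisen ring contraction forming C9–C10.** The carbocycle is disconnected at C9–C10. Heating the 14-membered cyclic enol ether A4 (a methylenated macrolactone) would give the carbocyclic C11 ketone A5 by [3,3] rearrangement.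
- For: the ring is first closed as an ester, a dependable closure. The C–C bond then forms in a unimolecular step, and the C8 methylene appears with fixed regiochemistry. Here it is stronger than the chosen route, whose nickel closure depends on ligand-controlled regiochemistry.
- Against: A5 has no lactone. The C15/C16 arm is a protected hydroxyethyl chain, and C12 is a protected tertiary alcohol. After the key step come deprotection, oxidation to the acid, lactonisation onto a hindered tertiary hydroxyl, reduction of the C11 ketone next to quaternary C12 with control, and methylenation. All of C1, C2, C4, C7 and C12 must be set separately in the linear precursor, and the rearrangement must fold inside a ring that already contains the oxolane.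
- Comparison: the chosen route has the lactone and the C11/C12 pair in place from the aldol and the oxygen insertion, with fewer protecting-group operations.

**Alternative 3: macrocyclising nitrile oxide cycloaddition.** The ring is disconnected at C2–C3 and O–C4. A nitrile oxide on C2, generated from a nitromethyl group on C1, would add to the C3=C4 alkene and give the isoxazoline-fused macrocycle A6.
- For: it can use the same carvone-derived lactone. It makes two bonds while closing the ring, the regiochemistry (oxygen to the substituted carbon) is dependable, and the isoxazoline masks the C2 ketone and the C4 oxygen. The macrocyclisation needs no regiocontrol by a ligand, which is a point in its favour.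
- Against: the isopropenyl group must be degraded to a one-carbon nitromethyl unit, although its two carbons are exactly C2 and C3. C4 is fixed irreversibly in the cyclisation with no nearby control element. Nitrile oxide dimerisation competes with 14-ring formation. The oxolane must then be closed by a tertiary alcohol attacking an allyl system at C7, a difficult etherification.
- Comparison: in the chosen route the oxa-Michael addition is reversible, so C4 can correct itself, and the isopropenyl carbons are used as they stand.

Key step: step 6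

## Route

**Step 1**
Reactants: 1 pent-4-yn-1-ol
Product: 2 pent-4-ynal
Conditions: PhI(OAc)2 (1.1 equiv), TEMPO (0.1 equiv), CH2Cl2, rt; short-path distillation
Reagents that add atoms: none
Why: TEMPO-catalysed oxidation with a hypervalent iodine co-oxidant takes the primary alcohol to the aldehyde without over-oxidation and leaves the alkyne alone.

**Step 2**
Reactants: 3 (R)-carvone
Product: 5 (1S,6R)-3,7,7-trimethylbicyclo[4.1.0]hept-3-en-2-one, via carvone hydrobromide 4 (not isolated)
Conditions: HBr (33% in AcOH), 0 °C; evaporate; KOH, MeOH, 0 °C, short contact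
Reagents that add atoms: none
Why: Markovnikov addition of HBr to the isopropenyl group gives tertiary bromide 4; cold methanolic KOH forms the cross-conjugated dienolate at C15, which displaces bromide (3-exo-tet alkylation) and closes the C2–C15 cyclopropane. The ring fusion can only be cis and C1 keeps its configuration; short contact avoids base-induced ring enlargement.

**Step 3**
Reactants: 5 (1S,6R)-3,7,7-trimethylbicyclo[4.1.0]hept-3-en-2-one; 2 pent-4-ynal
Product: 7 (1S,3S,6R)-3-[(1S)-1-hydroxypent-4-yn-1-yl]-3,7,7-trimethylbicyclo[4.1.0]heptan-2-one, via lithium enolate 6 (not isolated)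
Conditions: LiBH(s-Bu)3 (1.05 equiv), THF, −78 °C; then 2, −78 °C; AcOH, −78 °C
Reagents that add atoms: none
Why: Conjugate hydride addition gives the regiodefined lithium enolate 6, which adds to the aldehyde through a Zimmerman–Traxler chair (reductive aldol reaction). The endo methyl of the gem-dimethylcyclopropane shields one face of C12, so the aldehyde enters anti to the C2 bridge and C12 is set with the side chain trans to the future C1 substituent. The ring-locked E(O)-enolate with the aldehyde chain equatorial sets C11 (C20 methyl and hydroxyl syn in the extended chain).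

**Step 4**
Reactants: 7 (1S,3S,6R)-3-[(1S)-1-hydroxypent-4-yn-1-yl]-3,7,7-trimethylbicyclo[4.1.0]heptan-2-one
Product: 8 (2S,5R)-5-(2-bromopropan-2-yl)-2-[(1S)-1-hydroxypent-4-yn-1-yl]-2-methylcyclohexan-1-one
Conditions: HBr (33% in AcOH, 1.5 equiv), CH2Cl2, −20 °C, 15 min
Reagents that add atoms: hydrogen bromide, Br
Why: Acid opening of a cyclopropyl ketone (homoconjugate addition of HBr): protonation at C15 breaks the C15–C2 bond that leads to the tertiary cation at C2, and bromide captures it. C1 and C12 are not involved, and the terminal alkyne adds HBr much more slowly at this temperature.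

**Step 5**
Reactants: 8 (2S,5R)-5-(2-bromopropan-2-yl)-2-[(1S)-1-hydroxypent-4-yn-1-yl]-2-methylcyclohexan-1-one
Product: 10 (2S,5R)-2-[(1S)-1-(tert-butyldimethylsilyloxy)pent-4-yn-1-yl]-2-methyl-5-(prop-1-en-2-yl)cyclohexan-1-one, via bromo silyl ether 9 (not isolated)
Conditions: TBSOTf, 2,6-lutidine, CH2Cl2, −78 → 0 °C; then DBU, 40 °C
Reagents that add atoms: tert-butyldimethylsilyl triflate, CC(C)(C)[Si](C)(C)OS(=O)(=O)C(F)(F)F
Why: The silyl triflate with a hindered pyridine silylates the neopentyl-type C11 alcohol without touching the ketone. The amidine base then removes HBr by E2 from the tertiary bromide, preferentially through the six unhindered methyl hydrogens, which restores the isopropenyl group. DBU is too weak to form the C15 enolate that would re-close the cyclopropane.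

**Step 6 (key step)**
Reactants: 10 (2S,5R)-2-[(1S)-1-(tert-butyldimethylsilyloxy)pent-4-yn-1-yl]-2-methyl-5-(prop-1-en-2-yl)cyclohexan-1-one
Product: 12 (4R,7S)-7-[(1S)-1-(tert-butyldimethylsilyloxy)pent-4-yn-1-yl]-7-methyl-4-(prop-1-en-2-yl)oxepan-2-one, via Criegee adduct 11 (not isolated)
Conditions: Me3SiOOSiMe3 (2 equiv), Me3SiOTf (0.2 equiv), CH2Cl2, −40 → −20 °C
Reagents that add atoms: bis(trimethylsilyl) peroxide, C[Si](C)(C)OO[Si](C)(C)C
Why: The silyl triflate silylates the C16 carbonyl oxygen and the silyl peroxide adds to the resulting oxocarbenium ion to give Criegee adduct 11; activation of the distal peroxide oxygen then triggers loss of hexamethyldisiloxane with concerted 1,2-shift of C12 from C16 to oxygen. The closest known reaction type is the Baeyer–Villiger oxidation of ketones with a silyl peroxide and a silyl triflate in an aprotic medium. The seven-membered ring is not closed by a cyclisation: it arises by ring expansion, the six-membered ketone gaining one ring atom through the 1,2-shift. C12 migrates with retention, because the migrating carbon keeps its bonding pair and moves suprafacially onto oxygen, so the tertiary C12–O stereocentre (S) takes over the configuration set in step 3. The step needs C12 and not the C15 methylene to migrate: the fully substituted carbon stabilises the developing positive charge far better, and in the chair adduct its ring bond can lie antiperiplanar to the O–O bond. It also needs the isopropenyl alkene and the alkyne to stay untouched: no peracid is present, and the silyl peroxide does not epoxidise. The C11 silyl ether is the only Lewis-acid-sensitive group, and substoichiometric triflate at low temperature should leave it in place.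

**Step 7**
Reactants: 12 (4R,7S)-7-[(1S)-1-(tert-butyldimethylsilyloxy)pent-4-yn-1-yl]-7-methyl-4-(prop-1-en-2-yl)oxepan-2-one
Product: 13 (4R,7S)-7-[(1S)-1-(tert-butyldimethylsilyloxy)pent-4-yn-1-yl]-4-(3-chloroprop-1-en-2-yl)-7-methyloxepan-2-one
Conditions: Ca(OCl)2, solid CO2, CH2Cl2/H2O, 0 °C
Reagents that add atoms: calcium hypochlorite, [Ca+2].[O-]Cl.[O-]Cl
Why: Ene-type allylic chlorination by hypochlorous acid generated at near-neutral pH: the electron-rich 1,1-disubstituted alkene is chlorinated at its terminus with shift of the double bond into the methyl group, giving the 2-substituted allyl chloride. Lactone, silyl ether and alkyne should not react under these buffered two-phase conditions.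

**Step 8**
Reactants: 13 (4R,7S)-7-[(1S)-1-(tert-butyldimethylsilyloxy)pent-4-yn-1-yl]-4-(3-chloroprop-1-en-2-yl)-7-methyloxepan-2-one; 14 5,5-dimethoxypentan-2-one
Product: 15 (4R,7S)-7-[(1S)-1-(tert-butyldimethylsilyloxy)pent-4-yn-1-yl]-4-(4-hydroxy-7,7-dimethoxy-4-methylhept-1-en-2-yl)-7-methyloxepan-2-one (C4 epimers)
Conditions: Zn dust, THF/sat. aq NH4Cl (1:1), 0 °C → rt
Reagents that add atoms: none
Why: Barbier allylation in aqueous medium: the allylzinc species formed on the metal adds to the methyl ketone of 14 and forms C3–C4; its two termini are equivalent, so one constitution results. No strong base is present, so the alkyne C–H, the lactone and C1 are safe. C4 forms as a mixture, which does not matter because it becomes sp2 in step 10.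

**Step 9**
Reactants: 15 (4R,7S)-7-[(1S)-1-(tert-butyldimethylsilyloxy)pent-4-yn-1-yl]-4-(4-hydroxy-7,7-dimethoxy-4-methylhept-1-en-2-yl)-7-methyloxepan-2-one
Product: 17 (4R,7S)-7-[(1S)-1-(tert-butyldimethylsilyloxy)pent-4-yn-1-yl]-4-(3-hydroxy-6,6-dimethoxy-3-methylhexanoyl)-7-methyloxepan-2-one, via secondary ozonide 16 (not isolated)
Conditions: O3, CH2Cl2, −78 °C, to dye-indicator end point; then Me2S, −78 °C → rt
Reagents that add atoms: ozone, [O-][O+]=O
Why: Ozonolysis: the electron-rich 1,1-disubstituted alkene reacts far faster than the alkyne, and the reaction is stopped at the indicator end point. Reduction of ozonide 16 with the sulfide gives the C2 ketone.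

**Step 10**
Reactants: 17 (4R,7S)-7-[(1S)-1-(tert-butyldimethylsilyloxy)pent-4-yn-1-yl]-4-(3-hydroxy-6,6-dimethoxy-3-methylhexanoyl)-7-methyloxepan-2-one
Product: 18 (4R,7S)-7-[(1S)-1-(tert-butyldimethylsilyloxy)pent-4-yn-1-yl]-4-[(2E)-6,6-dimethoxy-3-methylhex-2-enoyl]-7-methyloxepan-2-one
Conditions: Burgess reagent, toluene, 50 °C
Reagents that add atoms: none
Why: Burgess dehydration: the tertiary C4 alcohol forms a sulfamate ester that undergoes syn-elimination through the acidic C3 hydrogens next to the ketone, giving the conjugated enone. The reagent is neutral, so neither retro-aldol cleavage nor epimerisation at C1 is expected.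

**Step 11**
Reactants: 18 (4R,7S)-7-[(1S)-1-(tert-butyldimethylsilyloxy)pent-4-yn-1-yl]-4-[(2E)-6,6-dimethoxy-3-methylhex-2-enoyl]-7-methyloxepan-2-one
Product: 19 (4R,7S)-7-[(1S)-1-(tert-butyldimethylsilyloxy)pent-4-yn-1-yl]-7-methyl-4-[(2E)-3-methyl-6-oxohex-2-enoyl]oxepan-2-one
Conditions: p-TsOH·H2O (0.1 equiv), THF/H2O (4:1), rt
Reagents that add atoms: water, O
Why: Acid-catalysed hydrolysis of the dimethyl acetal to the C7 aldehyde. The hindered secondary silyl ether, the lactone and the enone should tolerate catalytic sulfonic acid in wet THF at room temperature.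

**Step 12**
Reactants: 19 (4R,7S)-7-[(1S)-1-(tert-butyldimethylsilyloxy)pent-4-yn-1-yl]-7-methyl-4-[(2E)-3-methyl-6-oxohex-2-enoyl]oxepan-2-one
Product: 20 (1R,7R,11S,12S,3E)-11-(tert-butyldimethylsilyloxy)-2-oxo-7-(triethylsilyloxy)-17-norcembra-3,8(19)-dien-16,12-olide
Conditions: Ni(cod)2 (0.3 equiv), 1,3-bis(2,6-diisopropylphenyl)imidazolium chloride (0.3 equiv), KOt-Bu (0.3 equiv), Et3SiH (5 equiv), THF, rt, syringe-pump addition of 19 to 2 mM
Reagents that add atoms: triethylsilane, CC[SiH](CC)CC
Why: Nickel-catalysed reductive alkyne–aldehyde coupling: zerovalent nickel with the bulky carbene binds both partners, oxidative cyclisation gives an oxanickelacyclopentene, and σ-bond metathesis with the silane followed by C–H reductive elimination releases the silyl ether. The large ligand turns the alkyne so that C8, not the terminal C19, bonds to C7 (exo mode); this closes the 14-membered ring and leaves C19 as the methylene, while slow addition at high dilution suppresses oligomers. C7 forms without a neighbouring control element: the 7R epimer is expected from closure through the extended conformer that keeps the E-enone and the lactone apart, and this is the least secure stereocentre of the route.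

**Step 13**
Reactants: 20 (1R,7R,11S,12S,3E)-11-(tert-butyldimethylsilyloxy)-2-oxo-7-(triethylsilyloxy)-17-norcembra-3,8(19)-dien-16,12-olide
Product: 22 (1R,4S,7R,11S,12S)-11-(tert-butyldimethylsilyloxy)-4,7-epoxy-2-oxo-17-norcembr-8(19)-en-16,12-olide, via C7 hydroxy enone 21 (not isolated)
Conditions: CSA (0.2 equiv), CH2Cl2/MeOH (5:1), 0 °C → rt
Reagents that add atoms: none
Why: Acidic methanolysis removes the triethylsilyl group far faster than the hindered C11 silyl ether; the freed C7 hydroxyl of 21 then adds across the ring to C4 of the protonated enone (transannular 5-exo-trig oxa-Michael addition). The addition is reversible, so C4 should settle in the configuration that bridges C3 and C8 cis on the oxolane (4S for 7R), the less strained way to span the ten-carbon tether. Acid rather than base is used to limit enolisation at C1.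

**Step 14**
Reactants: 22 (1R,4S,7R,11S,12S)-11-(tert-butyldimethylsilyloxy)-4,7-epoxy-2-oxo-17-norcembr-8(19)-en-16,12-olide
Product: 23 (1R,2S,4S,7R,11S,12S)-11-(tert-butyldimethylsilyloxy)-4,7-epoxy-2-hydroxy-17-norcembr-8(19)-en-16,12-olide
Conditions: Zn(BH4)2, Et2O, −30 °C; AcOH quench at −30 °C
Reagents that add atoms: none
Why: Chelation-controlled reduction of a β-alkoxy ketone: zinc bridges the C2 carbonyl and the oxolane oxygen on C4, and external hydride attacks the chelate anti to the C5 ring branch, giving the 1,3-syn arrangement of C2–OH and C4–O, that is 2S. The weakly nucleophilic zinc alkoxide and the cold acidic quench are chosen because a free C2 alkoxide could attack C16 and reorganise the lactone.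

**Step 15**
Reactants: 23 (1R,2S,4S,7R,11S,12S)-11-(tert-butyldimethylsilyloxy)-4,7-epoxy-2-hydroxy-17-norcembr-8(19)-en-16,12-olide
Product: 24 (1R,2S,4S,7R,11S,12S)-11-(tert-butyldimethylsilyloxy)-4,7-epoxy-2-(triethylsilyloxy)-17-norcembr-8(19)-en-16,12-olide
Conditions: Et3SiOTf, 2,6-lutidine, CH2Cl2, −78 °C
Reagents that add atoms: triethylsilyl triflate, CC[Si](CC)(CC)OS(=O)(=O)C(F)(F)F
Why: Silylation with a silyl triflate and a hindered pyridine. The C2 hydroxyl must be masked because its alkoxide, γ to C16, could open the seven-membered lactone in favour of a five-membered one under the basic conditions of step 16.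

**Step 16**
Reactants: 24 (1R,2S,4S,7R,11S,12S)-11-(tert-butyldimethylsilyloxy)-4,7-epoxy-2-(triethylsilyloxy)-17-norcembr-8(19)-en-16,12-olide
Product: 26 (1R,2S,4S,7R,11S,12S)-11-(tert-butyldimethylsilyloxy)-17-(dimethylamino)-4,7-epoxy-2-(triethylsilyloxy)cembr-8(19)-en-16,12-olide (C15 epimers), via lithium lactone enolate 25 (not isolated)
Conditions: LiN(i-Pr)2 (1.2 equiv), THF, −78 °C; then CH2=NMe2+ I− (3 equiv), −78 → 0 °C
Reagents that add atoms: dimethyl(methylidene)ammonium iodide, C[N+](C)=C.[I-]
Why: Aminomethylation of a lactone enolate (Mannich reaction with a preformed iminium salt): C15 carries the only acidic hydrogens, and enolate 25 is trapped there by the iminium ion. The new C15 centre is a mixture, which is removed in step 17.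

**Step 17**
Reactants: 26 (1R,2S,4S,7R,11S,12S)-11-(tert-butyldimethylsilyloxy)-17-(dimethylamino)-4,7-epoxy-2-(triethylsilyloxy)cembr-8(19)-en-16,12-olide
Product: 28 (1R,2S,4S,7R,11S,12S)-11-(tert-butyldimethylsilyloxy)-4,7-epoxy-2-(triethylsilyloxy)cembra-8(19),15(17)-dien-16,12-olide, via trimethylammonium iodide 27 (not isolated)
Conditions: MeI, CH2Cl2/MeOH, rt; then sat. aq NaHCO3, rt
Reagents that add atoms: none
Why: Quaternisation of the amine with methyl iodide and base-induced elimination of trimethylamine from ammonium salt 27 give the exocyclic C15=C17 alkene. Bicarbonate is too weak to affect the lactone or the silyl ethers.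

**Step 18**
Reactants: 28 (1R,2S,4S,7R,11S,12S)-11-(tert-butyldimethylsilyloxy)-4,7-epoxy-2-(triethylsilyloxy)cembra-8(19),15(17)-dien-16,12-olide
Product: 29 (1R,2S,4S,7R,11S,12S)-4,7-epoxy-2,11-dihydroxycembra-8(19),15(17)-dien-16,12-olide (CNP0289823.1)
Conditions: 48% aq HF, MeCN, 0 °C → rt
Reagents that add atoms: none
Why: Acidic fluoride cleaves both silyl ethers. No alkoxide is formed, so neither translactonisation by the C2 hydroxyl nor conjugate addition to the methylene lactone is expected.

## Compound list

1 | pent-4-yn-1-ol | C#CCCCO | starting material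
2 | pent-4-ynal | C#CCCC=O | intermediate
3 | (R)-carvone | CC1=CC[C@@H](C(C)=C)CC1=O | starting material
4 | (5R)-5-(2-bromopropan-2-yl)-2-methylcyclohex-2-en-1-one (carvone hydrobromide, formed in situ) | CC1=CC[C@@H](C(C)(C)Br)CC1=O | intermediate
5 | (1S,6R)-3,7,7-trimethylbicyclo[4.1.0]hept-3-en-2-one | CC1=CC[C@H]2C(C)(C)[C@H]2C1=O | intermediate
6 | lithium (1S,6R)-3,7,7-trimethylbicyclo[4.1.0]hept-2-en-2-olate (formed in situ) | [Li+].[O-]C1=C(C)CC[C@H]2C(C)(C)[C@@H]12 | intermediate
7 | (1S,3S,6R)-3-[(1S)-1-hydroxypent-4-yn-1-yl]-3,7,7-trimethylbicyclo[4.1.0]heptan-2-one | [C@H]12C(=O)[C@@]([C@@H](O)CCC#C)(C)CC[C@H]1C2(C)C | intermediate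
8 | (2S,5R)-5-(2-bromopropan-2-yl)-2-[(1S)-1-hydroxypent-4-yn-1-yl]-2-methylcyclohexan-1-one | C1C(=O)[C@@]([C@@H](O)CCC#C)(C)CC[C@H]1C(C)(C)Br | intermediate
9 | (2S,5R)-5-(2-bromopropan-2-yl)-2-[(1S)-1-(tert-butyldimethylsilyloxy)pent-4-yn-1-yl]-2-methylcyclohexan-1-one (formed in situ) | C1C(=O)[C@@]([C@@H](O[Si](C)(C)C(C)(C)C)CCC#C)(C)CC[C@H]1C(C)(C)Br | intermediate
10 | (2S,5R)-2-[(1S)-1-(tert-butyldimethylsilyloxy)pent-4-yn-1-yl]-2-methyl-5-(prop-1-en-2-yl)cyclohexan-1-one | C1C(=O)[C@@]([C@@H](O[Si](C)(C)C(C)(C)C)CCC#C)(C)CC[C@H]1C(C)=C | intermediate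
11 | Criegee adduct of 10: 1-(trimethylsilyloxy)-1-(trimethylsilylperoxy)cyclohexane, C16 unassigned (formed in situ) | C1C(O[Si](C)(C)C)(OO[Si](C)(C)C)[C@@]([C@@H](O[Si](C)(C)C(C)(C)C)CCC#C)(C)CC[C@H]1C(C)=C | intermediate
12 | (4R,7S)-7-[(1S)-1-(tert-butyldimethylsilyloxy)pent-4-yn-1-yl]-7-methyl-4-(prop-1-en-2-yl)oxepan-2-one | C1C(=O)O[C@@]([C@@H](O[Si](C)(C)C(C)(C)C)CCC#C)(C)CC[C@H]1C(C)=C | intermediate
13 | (4R,7S)-7-[(1S)-1-(tert-butyldimethylsilyloxy)pent-4-yn-1-yl]-4-(3-chloroprop-1-en-2-yl)-7-methyloxepan-2-one | C1C(=O)O[C@@]([C@@H](O[Si](C)(C)C(C)(C)C)CCC#C)(C)CC[C@H]1C(=C)CCl | intermediate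
14 | 5,5-dimethoxypentan-2-one | CC(=O)CCC(OC)OC | starting material
15 | (4R,7S)-7-[(1S)-1-(tert-butyldimethylsilyloxy)pent-4-yn-1-yl]-4-(4-hydroxy-7,7-dimethoxy-4-methylhept-1-en-2-yl)-7-methyloxepan-2-one (C4 epimers) | C1C(=O)O[C@@]([C@@H](O[Si](C)(C)C(C)(C)C)CCC#C)(C)CC[C@H]1C(=C)CC(C)(O)CCC(OC)OC | intermediate
16 | secondary ozonide (1,2,4-trioxolane) of 15 (formed in situ) | C1C(=O)O[C@@]([C@@H](O[Si](C)(C)C(C)(C)C)CCC#C)(C)CC[C@H]1C2(OCOO2)CC(C)(O)CCC(OC)OC | intermediate
17 | (4R,7S)-7-[(1S)-1-(tert-butyldimethylsilyloxy)pent-4-yn-1-yl]-4-(3-hydroxy-6,6-dimethoxy-3-methylhexanoyl)-7-methyloxepan-2-one (C4 epimers) | C1C(=O)O[C@@]([C@@H](O[Si](C)(C)C(C)(C)C)CCC#C)(C)CC[C@H]1C(=O)CC(C)(O)CCC(OC)OC | intermediate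
18 | (4R,7S)-7-[(1S)-1-(tert-butyldimethylsilyloxy)pent-4-yn-1-yl]-4-[(2E)-6,6-dimethoxy-3-methylhex-2-enoyl]-7-methyloxepan-2-one | C1C(=O)O[C@@]([C@@H](O[Si](C)(C)C(C)(C)C)CCC#C)(C)CC[C@H]1C(=O)/C=C(\C)CCC(OC)OC | intermediate
19 | (4R,7S)-7-[(1S)-1-(tert-butyldimethylsilyloxy)pent-4-yn-1-yl]-7-methyl-4-[(2E)-3-methyl-6-oxohex-2-enoyl]oxepan-2-one | C1C(=O)O[C@@]([C@@H](O[Si](C)(C)C(C)(C)C)CCC#C)(C)CC[C@H]1C(=O)/C=C(\C)CCC=O | intermediate
20 | (1R,7R,11S,12S,3E)-11-(tert-butyldimethylsilyloxy)-2-oxo-7-(triethylsilyloxy)-17-norcembra-3,8(19)-dien-16,12-olide | C1C(=O)O[C@@]2(C)CC[C@H]1C(=O)/C=C(\C)CC[C@@H](O[Si](CC)(CC)CC)C(=C)CC[C@@H]2O[Si](C)(C)C(C)(C)C | intermediate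
21 | (1R,7R,11S,12S,3E)-11-(tert-butyldimethylsilyloxy)-7-hydroxy-2-oxo-17-norcembra-3,8(19)-dien-16,12-olide (formed in situ) | C1C(=O)O[C@@]2(C)CC[C@H]1C(=O)/C=C(\C)CC[C@@H](O)C(=C)CC[C@@H]2O[Si](C)(C)C(C)(C)C | intermediate
22 | (1R,4S,7R,11S,12S)-11-(tert-butyldimethylsilyloxy)-4,7-epoxy-2-oxo-17-norcembr-8(19)-en-16,12-olide | C1C(=O)O[C@@]2(C)CC[C@H]1C(=O)C[C@]3(C)CC[C@@H](O3)C(=C)CC[C@@H]2O[Si](C)(C)C(C)(C)C | intermediate
23 | (1R,2S,4S,7R,11S,12S)-11-(tert-butyldimethylsilyloxy)-4,7-epoxy-2-hydroxy-17-norcembr-8(19)-en-16,12-olide | C1C(=O)O[C@@]2(C)CC[C@H]1[C@@H](O)C[C@]3(C)CC[C@@H](O3)C(=C)CC[C@@H]2O[Si](C)(C)C(C)(C)C | intermediate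
24 | (1R,2S,4S,7R,11S,12S)-11-(tert-butyldimethylsilyloxy)-4,7-epoxy-2-(triethylsilyloxy)-17-norcembr-8(19)-en-16,12-olide | C1C(=O)O[C@@]2(C)CC[C@H]1[C@@H](O[Si](CC)(CC)CC)C[C@]3(C)CC[C@@H](O3)C(=C)CC[C@@H]2O[Si](C)(C)C(C)(C)C | intermediate
25 | lithium enolate of 24 (C15=C16–OLi, formed in situ) | C1=C([O-])O[C@@]2(C)CC[C@H]1[C@@H](O[Si](CC)(CC)CC)C[C@]3(C)CC[C@@H](O3)C(=C)CC[C@@H]2O[Si](C)(C)C(C)(C)C.[Li+] | intermediate
26 | (1R,2S,4S,7R,11S,12S)-11-(tert-butyldimethylsilyloxy)-17-(dimethylamino)-4,7-epoxy-2-(triethylsilyloxy)cembr-8(19)-en-16,12-olide (C15 epimers) | CN(C)CC1C(=O)O[C@@]2(C)CC[C@H]1[C@@H](O[Si](CC)(CC)CC)C[C@]3(C)CC[C@@H](O3)C(=C)CC[C@@H]2O[Si](C)(C)C(C)(C)C | intermediate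
27 | 17-(trimethylammonio) iodide of 26 (formed in situ) | C[N+](C)(C)CC1C(=O)O[C@@]2(C)CC[C@H]1[C@@H](O[Si](CC)(CC)CC)C[C@]3(C)CC[C@@H](O3)C(=C)CC[C@@H]2O[Si](C)(C)C(C)(C)C.[I-] | intermediate
28 | (1R,2S,4S,7R,11S,12S)-11-(tert-butyldimethylsilyloxy)-4,7-epoxy-2-(triethylsilyloxy)cembra-8(19),15(17)-dien-16,12-olide | C=C1C(=O)O[C@@]2(C)CC[C@H]1[C@@H](O[Si](CC)(CC)CC)C[C@]3(C)CC[C@@H](O3)C(=C)CC[C@@H]2O[Si](C)(C)C(C)(C)C | intermediate
29 | (1R,2S,4S,7R,11S,12S)-4,7-epoxy-2,11-dihydroxycembra-8(19),15(17)-dien-16,12-olide (CNP0289823.1) | C=C1C(=O)O[C@@]2(C)CC[C@H]1[C@@H](O)C[C@]1(C)CC[C@@H](O1)C(=C)CC[C@@H]2O | target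

## Step count and least certain steps

Total step count: 18. Longest linear sequence: 17 steps (3 → 29; the branch 1 → 2 joins at step 3 and is equally long).

**Step 6 (key step).** The most likely failure is slow addition of the silyl peroxide to the carbonyl flanked by quaternary C12. The Lewis acid would then strip the C11 silyl ether or draw the isopropenyl alkene into a Prins-type attack on the activated carbonyl. The fallback sets out from 9, isolated before DBU is added. There the alkene is still masked as the tertiary bromide, so a buffered peracid (m-CPBA, NaHCO3, CH2Cl2) can carry out the oxygen insertion without epoxidation and should give the bromo lactone F1. DBU then removes HBr, and the route is rejoined at 12.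

**Step 12.** Three things may go wrong: closure at the terminal alkyne carbon (endo mode), engagement of the enone by nickel, and poor facial selectivity at C7, which has no neighbouring control element. The fallback sets out from 18 and replaces the reductive coupling by a chromium-mediated vinyl halide–aldehyde closure, in which the position of the halide fixes the regiochemistry. Markovnikov hydrosilylation of the alkyne ([Cp*Ru(MeCN)3]PF6, Et3SiH) should give the 2-silylalkene F2, and iododesilylation (NIS, hexafluoroisopropanol, 0 °C) the 2-iodoalkene F3. Acetal hydrolysis as in step 11 gives the iodo enal F4. Closure with CrCl2 (divalent chromium, excess) and catalytic NiCl2 in DMSO/THF at high dilution, if needed with a chiral sulfonamide ligand on chromium to steer C7, returns to the route at 21, which is cyclised as in step 13.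

**Step 13.** The addition may stall on the enone side of the equilibrium, may close with the wrong facial selectivity at C4, or may be accompanied by epimerisation at C1 through the enol of the C2 ketone. The fallback sets out from 20 and makes the ether bond irreversibly. Buffered HF·pyridine gives 21, and 1,2-reduction (NaBH4, CeCl3, MeOH, −78 °C) the allylic diol F5. Iodoetherification with NIS (5-exo attack of the C7 hydroxyl on the tertiary C4) gives the iodo oxolane F6, and Bu3SnH/AIBN removes iodine to give the oxolane alcohol F7. Dess–Martin oxidation returns to the route at 22.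

**Step 14.** Hydride may be delivered under macrocyclic rather than chelate control, with poor facial selectivity at C2, and the C2 alkoxide may translactonise onto C16. The fallback sets out from 22 and corrects the centre by inversion. A reduction that favours the other face (for example NaBH4/CeCl3) is used on purpose to give the 2-epi alcohol F8. Mitsunobu reaction with chloroacetic acid (PPh3, DIAD) gives the inverted chloroacetate F9, and thiourea/NaHCO3 in ethanol cleaves it under neutral conditions, returning to the route at 23.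

**Step 5.** HBr may be lost toward C1 instead of the methyl groups, and the resulting alkene would then move into conjugation with the ketone. The cyclopropane may also re-close through the C15 enolate. The fallback sets out from 7 and avoids a halide and a base altogether. Hydrative opening (dilute H2SO4, THF/H2O) should give the diol F10, and TBSCl/imidazole silylates only the secondary hydroxyl to give the tertiary alcohol F11. Dehydration through the chlorosulfite (SOCl2, pyridine, 0 °C) returns to the route at 10.

## Further compounds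

F1 | step 6 | (4R,7S)-4-(2-bromopropan-2-yl)-7-[(1S)-1-(tert-butyldimethylsilyloxy)pent-4-yn-1-yl]-7-methyloxepan-2-one | C1C(=O)O[C@@]([C@@H](O[Si](C)(C)C(C)(C)C)CCC#C)(C)CC[C@H]1C(C)(C)Br
F2 | step 12 | (4R,7S)-7-[(1S)-1-(tert-butyldimethylsilyloxy)-4-(triethylsilyl)pent-4-en-1-yl]-4-[(2E)-6,6-dimethoxy-3-methylhex-2-enoyl]-7-methyloxepan-2-one | C1C(=O)O[C@@]([C@@H](O[Si](C)(C)C(C)(C)C)CCC(=C)[Si](CC)(CC)CC)(C)CC[C@H]1C(=O)/C=C(\C)CCC(OC)OC
F3 | step 12 | (4R,7S)-7-[(1S)-1-(tert-butyldimethylsilyloxy)-4-iodopent-4-en-1-yl]-4-[(2E)-6,6-dimethoxy-3-methylhex-2-enoyl]-7-methyloxepan-2-one | C1C(=O)O[C@@]([C@@H](O[Si](C)(C)C(C)(C)C)CCC(I)=C)(C)CC[C@H]1C(=O)/C=C(\C)CCC(OC)OC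
F4 | step 12 | (4R,7S)-7-[(1S)-1-(tert-butyldimethylsilyloxy)-4-iodopent-4-en-1-yl]-7-methyl-4-[(2E)-3-methyl-6-oxohex-2-enoyl]oxepan-2-one | C1C(=O)O[C@@]([C@@H](O[Si](C)(C)C(C)(C)C)CCC(I)=C)(C)CC[C@H]1C(=O)/C=C(\C)CCC=O
F5 | step 13 | (1R,7R,11S,12S,3E)-11-(tert-butyldimethylsilyloxy)-2,7-dihydroxy-17-norcembra-3,8(19)-dien-16,12-olide (C2 epimers) | C1C(=O)O[C@@]2(C)CC[C@H]1C(O)/C=C(\C)CC[C@@H](O)C(=C)CC[C@@H]2O[Si](C)(C)C(C)(C)C
F6 | step 13 | (1R,4S,7R,11S,12S)-11-(tert-butyldimethylsilyloxy)-4,7-epoxy-2-hydroxy-3-iodo-17-norcembr-8(19)-en-16,12-olide (C2 and C3 unassigned) | C1C(=O)O[C@@]2(C)CC[C@H]1C(O)C(I)[C@]3(C)CC[C@@H](O3)C(=C)CC[C@@H]2O[Si](C)(C)C(C)(C)C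
F7 | step 13 | (1R,4S,7R,11S,12S)-11-(tert-butyldimethylsilyloxy)-4,7-epoxy-2-hydroxy-17-norcembr-8(19)-en-16,12-olide (C2 epimers) | C1C(=O)O[C@@]2(C)CC[C@H]1C(O)C[C@]3(C)CC[C@@H](O3)C(=C)CC[C@@H]2O[Si](C)(C)C(C)(C)C
F8 | step 14 | (1R,2R,4S,7R,11S,12S)-11-(tert-butyldimethylsilyloxy)-4,7-epoxy-2-hydroxy-17-norcembr-8(19)-en-16,12-olide | C1C(=O)O[C@@]2(C)CC[C@H]1[C@H](O)C[C@]3(C)CC[C@@H](O3)C(=C)CC[C@@H]2O[Si](C)(C)C(C)(C)C
F9 | step 14 | (1R,2S,4S,7R,11S,12S)-11-(tert-butyldimethylsilyloxy)-2-(chloroacetoxy)-4,7-epoxy-17-norcembr-8(19)-en-16,12-olide | C1C(=O)O[C@@]2(C)CC[C@H]1[C@@H](OC(=O)CCl)C[C@]3(C)CC[C@@H](O3)C(=C)CC[C@@H]2O[Si](C)(C)C(C)(C)C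
F10 | step 5 | (2S,5R)-2-[(1S)-1-hydroxypent-4-yn-1-yl]-5-(2-hydroxypropan-2-yl)-2-methylcyclohexan-1-one | C1C(=O)[C@@]([C@@H](O)CCC#C)(C)CC[C@H]1C(C)(C)O
F11 | step 5 | (2S,5R)-2-[(1S)-1-(tert-butyldimethylsilyloxy)pent-4-yn-1-yl]-5-(2-hydroxypropan-2-yl)-2-methylcyclohexan-1-one | C1C(=O)[C@@]([C@@H](O[Si](C)(C)C(C)(C)C)CCC#C)(C)CC[C@H]1C(C)(C)O
A1 | alternative 1 | 2-methylfuran | Cc1ccco1
A2 | alternative 1 | (R)-4-phenyl-3-(propa-1,2-dien-1-yl)oxazolidin-2-one | C=C=CN1C(=O)OC[C@H]1c1ccccc1
A3 | alternative 1 | bridgehead-methyl 8-oxabicyclo[3.2.1]oct-6-en-3-one with the oxazolidinone next to the methyl bridgehead | C[C@]12O[C@H](C=C1)CC(=O)[C@@H]2N1C(=O)OC[C@H]1c1ccccc1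
A4 | alternative 2 | 14-membered cyclic enol ether (C11 exocyclic methylene, ring oxygen between C11 and the allylic CH2 on C8) | CC[Si](CC)(CC)O[C@@]1(C)CC[C@H](CCOCc2ccc(OC)cc2)[C@@H](O[Si](C)(C)C(C)(C)C)C[C@]2(C)CC[C@@H](O2)C(=C)COC1=C
A5 | alternative 2 | 14-membered carbocyclic C11 ketone with the C8 exocyclic methylene | CC[Si](CC)(CC)O[C@@]1(C)CC[C@H](CCOCc2ccc(OC)cc2)[C@@H](O[Si](C)(C)C(C)(C)C)C[C@]2(C)CC[C@@H](O2)C(=C)CCC1=O
A6 | alternative 3 | 14-membered carbocycle fused to the C2–C4 isoxazoline | C1C(=O)O[C@@]2(C)CC[C@H]1C3=NO[C@@](C3)(C)CC/C=C(COC(=O)OC)\CC[C@@H]2O[Si](C)(C)C(C)(C)C
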